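## The problem

Target 19 is a 3,4-dihydro-6H-isochromene-6,8(7H)-dione. Carbocyclic ring A (C4a–C5–C6–C7–C8–C8a) is fused along C4a–C8a to dihydropyran ring B (O2–C1–C8a–C4a–C4–C3). The two rings share one cross-conjugated chromophore, the vinylogous ester O2–C1=C8a–C8=O and the enone C4a=C5–C6=O.

There are two stereocentres. C3 (R) is a secondary ether carbon and can come from the chiral pool. C7 (R) is a fully substituted carbinol that carries methyl, the linoleate oxygen and both ring ketones. C3 and C7 sit at opposite ends of a flat bicycle, so C3 cannot steer C7 once the rings exist; control must be relayed while the chain is open.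

Several groups will not survive rough treatment:
- the C7 ketol between two carbonyl groups (acyloin shifts, retro-Claisen cleavage);
- the linoleate, with an α-CH2 poised for aldol closure onto C6 or C8 and a skipped Z,Z-diene that excludes hydrogenation, strong base and radical conditions late in the route;
- the C1 enol ether;
- C4–H, which is γ to the C6 enone with O2 in the β-position (ring-opening elimination).

The enabling feature is this: C7 bears CH3, O, C8 and the C6 ketone; the α-carbon of C6 (C5) is allylic to C4a; and C4, next to C3, carries no oxygen. That is the pattern left when an allylic C4 hydroxyl hands its oxygen to C7 through a Claisen rearrangement (C5–C6) followed by a 1,2-shift (C7–CH3), after a diazoacetoacetate has supplied C6, C7, C8 and the methyl group.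

## Retrosynthesis

**Ester C–O bond (19 ⇒ 16 + 18).** The linoleate is the most fragile part, so it is cut first and attached last. The precursors are the free ketol 16 and linoleoyl chloride 18, made from linoleic acid 17. The forward step must acylate a hindered tertiary alcohol without a base strong enough to deprotonate C4 or the new ester α-CH2.

**O2–C1 bond of ring B (16 ⇒ 15).** The vinylogous ester is a condensation product of a C1 hydroxymethylene group on C8a with the C3 hydroxyl. Cutting here, rather than cutting ring A first, leaves the monocyclic tricarbonyl compound 15 with C3–O still silylated. The forward step needs only acid, to remove the silyl group and lose water.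

**C8–C8a bond of ring A (15 ⇒ 14 ⇒ 13).** C8a is α to the C1 aldehyde and vinylogously α to the C6 ketone, and C8 is an ester carbon, so this is a Dieckmann disconnection to keto aldehyde 14 and, one functional-group step back, its dimethyl acetal 13. Neighbouring cuts (C5–C6, C6–C7) would place the bond-forming event at or next to the quaternary carbinol. This cut instead leaves C7 complete in an open-chain α-hydroxy-β-keto ester. The forward reaction must move the 5,6-alkene into conjugation and acylate at C8a, which is the only position that gives a six-membered ring.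

**C5–C6 and C7–CH3 (13 ⇒ 8 + 10; key step).** Hydroxy keto ester 13 is disconnected to allylic alcohol 8 and methyl 2-diazo-3-oxobutanoate 10. The forward sequence is:
- the carbenoid inserts into the C4 O–H bond;
- the Z enol allyl ether 11 rearranges [3,3] to form C5–C6 and cut C4–O, giving α-keto ester 12;
- a 1,2-methyl shift makes C7–CH3 and the C6 ketone.

This cut is preferred over an aldol or acylation at C6 because it builds the quaternary centre by rearrangement instead of intermolecular attack at a crowded carbon, and it takes its configuration from a secondary carbinol that is easy to set. Working through the Z enol, the chair with the C3-bearing group equatorial and the syn-chelated shift shows that the C4 carbinol must be R (C3 of the hexanol name of 8) to give 7R; the epimer would give 7S. The forward reaction asks for methyl, not the allylic CH2, to end on C7. That is the unproven point, and it is addressed in step 8.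

**C4–C4a and the C4 carbinol (8 ⇒ 7 ⇒ 6 ⇒ 3 + 5).** The 1,1-disubstituted allylic alcohol is cut between C4 and C4a to aldehyde 3 and enol triflate 5, joined by a Nozaki–Hiyama–Kishi coupling. Because that addition favours the wrong (Felkin, anti) epimer, the mixture 6 is oxidised to enone 7 and reduced under Felkin–Anh control, which for a ketone reduction gives the required syn alcohol 8. Aldehyde 3 comes from methyl (R)-lactate 1 through silyl ether 2, triflate 5 from 4,4-dimethoxybutan-2-one 4, and diazo ester 10 from methyl acetoacetate 9.

## Roads not taken

**Alternative 1:** cut C7–C8 of ring A.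
- Key step: a triazolium-derived carbene converts the C8 aldehyde of keto aldehyde A2 into an acyl anion equivalent that adds to the C7 methyl ketone of the side-chain 1,2-diketone, giving A1, which is the same compound as 16.
- Merits: C7 and ring A are made in one catalytic step; the catalyst controls C7 independently of C3; aldehyde–ketone benzoin closures to six-membered tertiary ketols are an established class; the product is one step from the target.
- Weak points: the C8 aldehyde of A2 is a vinylogous formate and a reluctant partner for the carbene. The 1,2-diketone is itself an acyl donor towards carbenes and offers a second ketone (C6) whose attack would give a five-membered ring. The base that liberates the carbene can deprotonate C4. The exocyclic alkene of A2 must have the geometry that lets C8 reach C7.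
- Comparison: this road is better in that its key reaction type has direct precedent for the bond it forms, whereas the migrating-group preference of the chosen plan is unproven. The chosen plan sets against it simple precursors from lactate, a relay that needs no chiral catalyst, and a fallback that reuses its intermediates.

**Alternative 2:** cut C8a–C1 and O2–C1.
- Key step: LiN(SiMe3)2 enolises the symmetric dione formate A4; the formyl group on the C3 oxygen is transferred to one of the two α-carbons, and acid closes O2–C1 to give A3.
- Merits: ring A is bought as a 2-methylcyclohexane-1,3-dione derivative; C7 becomes stereogenic by desymmetrisation, with no bond formed at the crowded centre; the sequence is short on paper and avoids open-chain tricarbonyl intermediates.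
- Weak points: the two α-carbons are distinguished only by a stereocentre on a flexible side chain, and both transfers pass through the same ring size. The relation between the C7 substituents and the side chain must be set beforehand. A3 still lacks the C4a=C5 double bond, so a dehydrogenation next to the quaternary ketol is needed.
- Comparison: fewer steps if the selection works. The chosen plan sets against it stereocontrol through ordered cyclic transition states instead of an untested remote induction, and the correct oxidation level of ring A without a late oxidation.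

**Alternative 3:** cut C8–C8a.
- Key step: CrCl2 with catalytic NiCl2 converts the C8a iodide of A6 into an alkenylchromium species that adds to the C8 aldehyde, giving the C8 carbinol A5, which is then oxidised to the target.
- Merits: a neutral, chemoselective ring closure that tolerates the linoleate. The ester is therefore in place before the sensitive bicycle exists, and the late acylation of a hindered ketol (the weakest late step of the chosen route) is avoided.
- Weak points: A6 holds every difficulty in the precursor. C7 must be made enantiopure by other means, with an aldehyde, a ketone and an acyloxy group on one carbon (deformylation, hydration, acyl migration). The linoleate α-CH2 can close onto C6 or C8 throughout. The iodo enol ether must be made with defined regiochemistry and geometry. An extra oxidation follows.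
- Comparison: better at the very end of the synthesis. The chosen plan sets against it a key step that creates C7, and a linoleate that is present in only one step.

Key step: step 8

Assumption: the species that rearranges is the Z enol (enol OH cis to the allyloxy oxygen) formed by internal proton transfer in the oxonium ylide, and the 1,2-shifts pass through the syn chelate of hydroxyl and ketone; on this basis the (3R)-alcohol 8, not its 3S epimer, maps onto 7R.

## Route

Step 1
Reactants: 1 methyl (2R)-2-hydroxypropanoate
Product: 2 methyl (2R)-2-[(tert-butyldimethylsilyl)oxy]propanoate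
Conditions: TBSCl, imidazole, DMF, rt
Reagents that add atoms: tert-butyldimethylsilyl chloride, C[Si](C)(Cl)C(C)(C)C
Why: Silyl ether formation at the secondary hydroxyl; the stereocentre is not touched and becomes C3 (R) of the target.

Step 2
Reactants: 2 methyl (2R)-2-[(tert-butyldimethylsilyl)oxy]propanoate
Product: 3 (2R)-2-[(tert-butyldimethylsilyl)oxy]propanal
Conditions: i-Bu2AlH, CH2Cl2, −78 °C; aq. potassium sodium tartrate
Reagents that add atoms: none
Why: Partial reduction of the ester stops at the aluminium hemiacetal at −78 °C and releases the aldehyde on work-up; the α-silyloxy aldehyde is used at once so that it does not epimerise.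

Step 3
Reactants: 4 4,4-dimethoxybutan-2-one
Product: 5 4,4-dimethoxybut-1-en-2-yl trifluoromethanesulfonate
Conditions: KN(SiMe3)2, THF, −78 °C; PhNTf2, −78 to 0 °C
Reagents that add atoms: N-phenylbis(trifluoromethanesulfonimide), FC(F)(F)S(=O)(=O)N(c1ccccc1)S(=O)(=O)C(F)(F)F
Why: Kinetic deprotonation at the unhindered methyl group and O-sulfonylation of the enolate (enol triflate synthesis); the low temperature keeps the regioisomeric enolate, which would expel methoxide, from forming.

Step 4
Reactants: 3 (2R)-2-[(tert-butyldimethylsilyl)oxy]propanal; 5 4,4-dimethoxybut-1-en-2-yl trifluoromethanesulfonate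
Product: 6 (2R,3RS)-2-[(tert-butyldimethylsilyl)oxy]-6,6-dimethoxy-4-methylidenehexan-3-ol
Conditions: CrCl2, NiCl2 (cat.), DMF, rt
Reagents that add atoms: none
Why: Nozaki–Hiyama–Kishi coupling: nickel inserts into the C–OTf bond, the alkenyl group passes to chromium and adds to the aldehyde, forming C4–C4a without touching acetal or silyl ether. The epimer ratio at the new carbinol does not matter because step 5 removes that centre.

Step 5
Reactants: 6 (2R,3RS)-2-[(tert-butyldimethylsilyl)oxy]-6,6-dimethoxy-4-methylidenehexan-3-ol
Product: 7 (2R)-2-[(tert-butyldimethylsilyl)oxy]-6,6-dimethoxy-4-methylidenehexan-3-one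
Conditions: Dess–Martin periodinane, pyridine, CH2Cl2, 0 °C to rt
Reagents that add atoms: none
Why: Dess–Martin oxidation converges both epimers on one enone; pyridine buffers the acetic acid, so the acetal survives and the α-silyloxy centre is not epimerised.

Step 6
Reactants: 7 (2R)-2-[(tert-butyldimethylsilyl)oxy]-6,6-dimethoxy-4-methylidenehexan-3-one
Product: 8 (2R,3R)-2-[(tert-butyldimethylsilyl)oxy]-6,6-dimethoxy-4-methylidenehexan-3-ol
Conditions: NaBH4, CeCl3·7H2O, MeOH, −78 °C
Reagents that add atoms: none
Why: Luche 1,2-reduction of the enone. The non-chelating silyloxy group should direct hydride by the polar Felkin–Anh model (C–O bond anti to the incoming hydride, approach past H), which for a ketone reduction gives the 2,3-syn alcohol, that is 3R (C4 of the target numbering).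

Step 7
Reactants: 9 methyl 3-oxobutanoate
Product: 10 methyl 2-diazo-3-oxobutanoate
Conditions: 4-acetamidobenzenesulfonyl azide, Et3N, MeCN, 0 °C to rt
Reagents that add atoms: 4-acetamidobenzenesulfonyl azide, CC(=O)Nc1ccc(cc1)S(=O)(=O)N=[N+]=[N-]
Why: Regitz diazo transfer to the active methylene of the β-keto ester.

Step 8
Reactants: 8 (2R,3R)-2-[(tert-butyldimethylsilyl)oxy]-6,6-dimethoxy-4-methylidenehexan-3-ol; 10 methyl 2-diazo-3-oxobutanoate
Product: 13 methyl (2R,5E,7R)-7-[(tert-butyldimethylsilyl)oxy]-5-(2,2-dimethoxyethyl)-2-hydroxy-2-methyl-3-oxooct-5-enoate, via Z enol allyl ether 11 (not isolated), via tertiary alpha-keto ester 12 (not isolated)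
Conditions: Rh2(OAc)4 (1 mol %), ClCH2CH2Cl, 80 °C, slow addition of 10; then MgBr2·OEt2, i-Pr2NEt, CH2Cl2, 0 °C to rt; AcOH, −78 °C
Reagents that add atoms: none
Why: Proposed new method: the closest known reaction type is the Rh2(OAc)4-initiated O–H insertion, Claisen rearrangement and α-ketol shift of 2-diazo-3-oxobutanoates with enantioenriched secondary allylic alcohols, in which, however, the allylic residue and not methyl is the group known to migrate, so a methyl-selective relay to this constitution is new. The rhodium carbenoid from 10 inserts into the O–H bond of 8 through an oxonium ylide whose proton passes internally to the ketone oxygen, giving Z enol ether 11; its chair [3,3] rearrangement with the C3-bearing group equatorial forms C5–C6, breaks C4–O and gives keto ester 12 with C3 trans to C5 on the new alkene and the C6 carbinol R. In the magnesium chelate that holds the C6 hydroxyl and the C7 ketone syn, methyl migrates suprafacially to C7 and creates C7–CH3 and the C6 ketone, so that 4R is carried through 6R to 7R; no ring is closed. The selectivity to be secured is methyl over the allylic CH2 as migrating group, and the design relies on thermodynamic instead of kinetic selection: under MgBr2·OEt2 and an amine the ketol shifts should be reversible, the isomer formed by allyl migration can pass on by a 1,2-shift of its ester group through the same syn chelate (a check of the three suprafacial shifts shows that this detour ends at the same constitution and the same 7R configuration), and only 13 has a C–H that is both allylic and α to a ketone, so it alone is drained as a chelated magnesium dienolate. Protonation of that dienolate at its α-carbon at −78 °C returns 13 as the β,γ-enone. The mild Lewis acid and amine pair is chosen over BF3·OEt2 so that the acetal and the silyl ether are not ionised and the tertiary hydroxyl is not trapped as a cyclic acetal. Chemoselectivity of the first stage rests on O–H insertion of acceptor-substituted carbenoids being much faster than cyclopropanation of the 1,1-disubstituted alkene or ylide formation at ether oxygens.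

Step 9
Reactants: 13 methyl (2R,5E,7R)-7-[(tert-butyldimethylsilyl)oxy]-5-(2,2-dimethoxyethyl)-2-hydroxy-2-methyl-3-oxooct-5-enoate
Product: 14 methyl (2R,5E,7R)-7-[(tert-butyldimethylsilyl)oxy]-2-hydroxy-2-methyl-3-oxo-5-(2-oxoethyl)oct-5-enoate
Conditions: LiBF4, MeCN/H2O (98:2), rt
Reagents that add atoms: water, O
Why: Lewis-acid-assisted hydrolysis of the dimethyl acetal under nearly neutral conditions, which should leave the secondary silyl ether and the tertiary ketol intact; the aldehyde is carried on crude.

Step 10
Reactants: 14 methyl (2R,5E,7R)-7-[(tert-butyldimethylsilyl)oxy]-2-hydroxy-2-methyl-3-oxo-5-(2-oxoethyl)oct-5-enoate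
Product: 15 (6R)-3-{(2R)-2-[(tert-butyldimethylsilyl)oxy]propyl}-6-hydroxy-2-(hydroxymethylidene)-6-methylcyclohex-3-ene-1,5-dione
Conditions: KOtBu (1.1 equiv), THF/t-BuOH, −20 to 0 °C; then 1 M HCl to pH 4
Reagents that add atoms: none
Why: tert-Butoxide moves the alkene into conjugation with C6 and generates the delocalised keto-aldehyde anion, which acylates itself at C8a with the methyl ester (Dieckmann condensation, 6-exo-trig, the only ring size open to it) to form C8–C8a. With one equivalent of base the charge stays on the carbon acid and then on the more acidic product, so the C7 hydroxyl remains protonated and the C6 and C8 carbonyls are shielded from ketol chemistry; C7 has no α-hydrogen and keeps its configuration.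

Step 11
Reactants: 15 (6R)-3-{(2R)-2-[(tert-butyldimethylsilyl)oxy]propyl}-6-hydroxy-2-(hydroxymethylidene)-6-methylcyclohex-3-ene-1,5-dione
Product: 16 (3R,7R)-7-hydroxy-3,7-dimethyl-3,4-dihydro-6H-isochromene-6,8(7H)-dione
Conditions: aq. HF (48 %), MeCN, 0 °C to rt
Reagents that add atoms: none
Why: Acidic desilylation frees the C3 hydroxyl, which condenses with the acidic hydroxymethylene group (addition–elimination at C1 with loss of water) to close ring B as the vinylogous ester; the C7 carbinol, flanked by two carbonyl groups, should not ionise.

Step 12
Reactants: 17 (9Z,12Z)-octadeca-9,12-dienoic acid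
Product: 18 (9Z,12Z)-octadeca-9,12-dienoyl chloride
Conditions: (COCl)2, DMF (cat.), CH2Cl2, 0 °C to rt
Reagents that add atoms: oxalyl chloride, O=C(Cl)C(Cl)=O
Why: Acid chloride formation through the chloroiminium species from DMF; the conditions are neutral and cold, so the skipped Z,Z-diene is not isomerised.

Step 13
Reactants: 16 (3R,7R)-7-hydroxy-3,7-dimethyl-3,4-dihydro-6H-isochromene-6,8(7H)-dione; 18 (9Z,12Z)-octadeca-9,12-dienoyl chloride
Product: 19 (3R,7R)-3,7-dimethyl-6,8-dioxo-3,4,7,8-tetrahydro-6H-isochromen-7-yl (9Z,12Z)-octadeca-9,12-dienoate
Conditions: pyridine, DMAP (cat.), CH2Cl2, 0 °C to rt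
Reagents that add atoms: none
Why: DMAP-catalysed acylation of the hindered tertiary alcohol through the N-acylpyridinium ion; pyridine is too weak a base to deprotonate C4 or the new ester α-CH2, so ring-opening elimination and aldol closure onto C6 or C8 should not compete.

## Compound list

1 | methyl (2R)-2-hydroxypropanoate (methyl (R)-lactate) | C[C@@H](O)C(=O)OC | starting material
2 | methyl (2R)-2-[(tert-butyldimethylsilyl)oxy]propanoate | C[C@@H](O[Si](C)(C)C(C)(C)C)C(=O)OC | intermediate
3 | (2R)-2-[(tert-butyldimethylsilyl)oxy]propanal | C[C@@H](O[Si](C)(C)C(C)(C)C)C=O | intermediate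
4 | 4,4-dimethoxybutan-2-one | CC(=O)CC(OC)OC | starting material
5 | 4,4-dimethoxybut-1-en-2-yl trifluoromethanesulfonate | C=C(CC(OC)OC)OS(=O)(=O)C(F)(F)F | intermediate
6 | (2R,3RS)-2-[(tert-butyldimethylsilyl)oxy]-6,6-dimethoxy-4-methylidenehexan-3-ol (both C3 epimers) | C[C@@H](O[Si](C)(C)C(C)(C)C)C(O)C(=C)CC(OC)OC | intermediate
7 | (2R)-2-[(tert-butyldimethylsilyl)oxy]-6,6-dimethoxy-4-methylidenehexan-3-one | C[C@@H](O[Si](C)(C)C(C)(C)C)C(=O)C(=C)CC(OC)OC | intermediate
8 | (2R,3R)-2-[(tert-butyldimethylsilyl)oxy]-6,6-dimethoxy-4-methylidenehexan-3-ol | C[C@@H](O[Si](C)(C)C(C)(C)C)[C@H](O)C(=C)CC(OC)OC | intermediate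
9 | methyl 3-oxobutanoate (methyl acetoacetate) | CC(=O)CC(=O)OC | starting material
10 | methyl 2-diazo-3-oxobutanoate | CC(=O)C(=[N+]=[N-])C(=O)OC | intermediate
11 | methyl (2Z)-2-{[(2R,3R)-2-[(tert-butyldimethylsilyl)oxy]-6,6-dimethoxy-4-methylidenehexan-3-yl]oxy}-3-hydroxybut-2-enoate | O/C(C)=C(\O[C@H](C(=C)CC(OC)OC)[C@@H](C)O[Si](C)(C)C(C)(C)C)C(=O)OC | intermediate (not isolated)
12 | methyl (3R,5Z,7R)-7-[(tert-butyldimethylsilyl)oxy]-5-(2,2-dimethoxyethyl)-3-hydroxy-3-methyl-2-oxooct-5-enoate (C4 trans to C7 on the alkene) | COC(=O)C(=O)[C@](C)(O)C/C(CC(OC)OC)=C/[C@@H](C)O[Si](C)(C)C(C)(C)C | intermediate (not isolated)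
13 | methyl (2R,5E,7R)-7-[(tert-butyldimethylsilyl)oxy]-5-(2,2-dimethoxyethyl)-2-hydroxy-2-methyl-3-oxooct-5-enoate | COC(=O)[C@](C)(O)C(=O)C/C(CC(OC)OC)=C/[C@@H](C)O[Si](C)(C)C(C)(C)C | intermediate
14 | methyl (2R,5E,7R)-7-[(tert-butyldimethylsilyl)oxy]-2-hydroxy-2-methyl-3-oxo-5-(2-oxoethyl)oct-5-enoate | COC(=O)[C@](C)(O)C(=O)C/C(CC=O)=C/[C@@H](C)O[Si](C)(C)C(C)(C)C | intermediate
15 | (6R)-3-{(2R)-2-[(tert-butyldimethylsilyl)oxy]propyl}-6-hydroxy-2-(hydroxymethylidene)-6-methylcyclohex-3-ene-1,5-dione (drawn as the hydroxymethylene tautomer) | O[C@]1(C)C(=O)C=C(C[C@@H](C)O[Si](C)(C)C(C)(C)C)C(=CO)C1=O | intermediate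
16 | (3R,7R)-7-hydroxy-3,7-dimethyl-3,4-dihydro-6H-isochromene-6,8(7H)-dione | O[C@]1(C)C(=O)C=C2C[C@@H](C)OC=C2C1=O | intermediate
17 | (9Z,12Z)-octadeca-9,12-dienoic acid (linoleic acid) | CCCCC/C=C\C/C=C\CCCCCCCC(=O)O | starting material
18 | (9Z,12Z)-octadeca-9,12-dienoyl chloride | CCCCC/C=C\C/C=C\CCCCCCCC(=O)Cl | intermediate
19 | (3R,7R)-3,7-dimethyl-6,8-dioxo-3,4,7,8-tetrahydro-6H-isochromen-7-yl (9Z,12Z)-octadeca-9,12-dienoate | CCCCC/C=C\C/C=C\CCCCCCCC(=O)O[C@]1(C)C(=O)C=C2C[C@@H](C)OC=C2C1=O | target

## Step count and least certain steps

Total: 13 steps. Longest linear sequence: 10 steps (1 → 2 → 3 → 6 → 7 → 8 → 13 → 14 → 15 → 16 → 19).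

**Step 8 (key step, proposed new method).** Three processes may go wrong.
- Migration of the allylic CH2 instead of methyl in the ketol stage. This is the kinetically preferred event in the known series, and the planned ester-shift and dienolate drain may fail to correct it.
- Leakage of enol 11 through its keto tautomer to the ester-hydrogen-bonded enol, which transfers chirality in the opposite sense and would erode the configuration at C7.
- Loss of silanolate from the dienolate.

If only the sense of transfer is wrong, the 3S epimer of 8, expected to be the major component of 6, can be used instead. The fallback for the step itself uses known chemistry and sets out from 8 (or from 6, since the carbinol configuration is then immaterial):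
- O-alkylation with Bu3SnCH2I and KH gives the stannylmethyl ether F1.
- n-BuLi at −78 °C triggers the Wittig–Still [2,3] rearrangement to the homoallylic alcohol F2, which carries C6 on C5.
- Dess–Martin oxidation gives the aldehyde F3.
- The lithium enolate of (2S,5S)-2-tert-butyl-5-methyl-1,3-dioxolan-4-one (from (S)-lactic acid and pivalaldehyde; LiN(i-Pr)2, THF, −78 °C) adds to F3 anti to the tert-butyl group. This sets C7 with retention relative to lactic acid, that is 7R, in the aldol adduct F4.
- Oxidation gives the ketone F5, and K2CO3 in methanol opens the dioxolanone to the 5Z isomer of 13, F6.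
- Steps 9 and 10 applied to F6 pass through the 5Z isomer of 14, F7, and arrive at 15, where the alkene geometry no longer exists.

**Step 6.** Facial selectivity of hydride delivery may be poor (a small hydride, and possible chelation by cerium), and some conjugate reduction is possible. Fallback by inversion instead of reduction: the 3S epimer, expected to predominate in 6 from the Felkin-controlled addition, is separated and subjected to Mitsunobu reaction with 4-nitrobenzoic acid to give the inverted ester F8; methanolysis with K2CO3 returns to the route at 8.

**Step 10.** The stabilised keto-aldehyde anion is a weak nucleophile and C8 is hindered, so C-acylation may be slow. That would leave room for intermolecular aldol condensation of the aldehyde or acyl shifts at the ketol. Fallback that closes ring B first and uses a more reactive dienolate: from 13, camphorsulfonic acid in methanol removes the silyl group and exchanges the acetal with the C3 hydroxyl to give the cyclic methyl acetal F9. KOtBu then conjugates the alkene, closes C8–C8a and expels methoxide from C1, and acidification returns to the route at 16.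

**Step 13.** Acylation of the hindered tertiary ketol may be slow, giving time for base-induced ring opening at C4/O2 or aldol closure of the product. Fallback with acid instead of base activation: 17 is converted with dicyclohexylcarbodiimide into linoleic anhydride F10, and 16 is acylated with F10 under Sc(OTf)3 catalysis at low temperature, returning to the route at 19.

## Further compounds

F1 | step 8 | tributyl({[(2R,3R)-2-[(tert-butyldimethylsilyl)oxy]-6,6-dimethoxy-4-methylidenehexan-3-yl]oxy}methyl)stannane | C[C@@H](O[Si](C)(C)C(C)(C)C)[C@H](OC[Sn](CCCC)(CCCC)CCCC)C(=C)CC(OC)OC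
F2 | step 8 | (3E,5R)-5-[(tert-butyldimethylsilyl)oxy]-3-(2,2-dimethoxyethyl)hex-3-en-1-ol (hydroxyethyl chain cis to C5) | OCC/C(CC(OC)OC)=C\[C@@H](C)O[Si](C)(C)C(C)(C)C
F3 | step 8 | (3E,5R)-5-[(tert-butyldimethylsilyl)oxy]-3-(2,2-dimethoxyethyl)hex-3-enal | O=CC/C(CC(OC)OC)=C\[C@@H](C)O[Si](C)(C)C(C)(C)C
F4 | step 8 | (2S,5R)-2-tert-butyl-5-{(5R)-5-[(tert-butyldimethylsilyl)oxy]-3-(2,2-dimethoxyethyl)-1-hydroxyhex-3-en-1-yl}-5-methyl-1,3-dioxolan-4-one (carbinol epimers) | C[C@]1(C(O)C/C(CC(OC)OC)=C\[C@@H](C)O[Si](C)(C)C(C)(C)C)O[C@H](C(C)(C)C)OC1=O
F5 | step 8 | (2S,5R)-2-tert-butyl-5-{(5R)-5-[(tert-butyldimethylsilyl)oxy]-3-(2,2-dimethoxyethyl)hex-3-enoyl}-5-methyl-1,3-dioxolan-4-one | C[C@]1(C(=O)C/C(CC(OC)OC)=C\[C@@H](C)O[Si](C)(C)C(C)(C)C)O[C@H](C(C)(C)C)OC1=O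
F6 | step 8 | methyl (2R,5Z,7R)-7-[(tert-butyldimethylsilyl)oxy]-5-(2,2-dimethoxyethyl)-2-hydroxy-2-methyl-3-oxooct-5-enoate | COC(=O)[C@](C)(O)C(=O)C/C(CC(OC)OC)=C\[C@@H](C)O[Si](C)(C)C(C)(C)C
F7 | step 8 | methyl (2R,5Z,7R)-7-[(tert-butyldimethylsilyl)oxy]-2-hydroxy-2-methyl-3-oxo-5-(2-oxoethyl)oct-5-enoate | COC(=O)[C@](C)(O)C(=O)C/C(CC=O)=C\[C@@H](C)O[Si](C)(C)C(C)(C)C
F8 | step 6 | (2R,3R)-2-[(tert-butyldimethylsilyl)oxy]-6,6-dimethoxy-4-methylidenehexan-3-yl 4-nitrobenzoate | C[C@@H](O[Si](C)(C)C(C)(C)C)[C@H](OC(=O)c1ccc(cc1)[N+](=O)[O-])C(=C)CC(OC)OC
F9 | step 10 | methyl (2R)-2-hydroxy-4-[(2R)-6-methoxy-2-methyl-5,6-dihydro-2H-pyran-4-yl]-2-methyl-3-oxobutanoate (acetal epimers) | COC(=O)[C@](C)(O)C(=O)CC1=C[C@@H](C)OC(OC)C1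
F10 | step 13 | (9Z,12Z)-octadeca-9,12-dienoic anhydride | CCCCC/C=C\C/C=C\CCCCCCCC(=O)OC(=O)CCCCCCC/C=C\C/C=C\CCCCC
A1 | alternative 1 | (3R,7R)-7-hydroxy-3,7-dimethyl-3,4-dihydro-6H-isochromene-6,8(7H)-dione (identical with 16) | O[C@]1(C)C(=O)C=C2C[C@@H](C)OC=C2C1=O
A2 | alternative 1 | (2R)-4-(2,3-dioxobutylidene)-2-methyl-3,4-dihydro-2H-pyran-5-carbaldehyde | C[C@@H]1CC(=CC(=O)C(C)=O)C(C=O)=CO1
A3 | alternative 2 | (3R,7R)-3,7-dimethyl-7-[(triethylsilyl)oxy]-3,4,4a,5-tetrahydro-6H-isochromene-6,8(7H)-dione, H4a cis to H3 | CC[Si](CC)(CC)O[C@]1(C)C(=O)C[C@H]2C[C@@H](C)OC=C2C1=O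
A4 | alternative 2 | (2R)-1-{4-methyl-3,5-dioxo-4-[(triethylsilyl)oxy]cyclohexyl}propan-2-yl formate (relative configuration of the two ring centres not assigned) | CC[Si](CC)(CC)OC1(C)C(=O)CC(C[C@@H](C)OC=O)CC1=O
A5 | alternative 3 | (3R,7S)-8-hydroxy-3,7-dimethyl-6-oxo-3,4,7,8-tetrahydro-6H-isochromen-7-yl (9Z,12Z)-octadeca-9,12-dienoate (one C8 epimer drawn) | CCCCC/C=C\C/C=C\CCCCCCCC(=O)O[C@]1(C)C(=O)C=C2C[C@@H](C)OC=C2[C@H]1O
A6 | alternative 3 | 1-[(2R)-5-iodo-2-methyl-2,3-dihydro-4H-pyran-4-ylidene]-3-methyl-2,4-dioxobutan-3-yl (9Z,12Z)-octadeca-9,12-dienoate, quaternary carbon configured as C7 of the target | CCCCC/C=C\C/C=C\CCCCCCCC(=O)O[C@@](C)(C=O)C(=O)C=C1C[C@@H](C)OC=C1I
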